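**Assumption:** the SMILES is read as the (3R)-isoflavan; MOMCl, NBS and ozone are treated as reagents and not numbered. The route is a paper design and has not been run.

## Retrosynthetic overview

1. Target ⇐ removal of two MOM groups ⇐ prenylation of an aryl bromide (Br/Li exchange) ⇐ chroman ring C by intramolecular aryl C–O coupling.
2. The 2,2-dimethyl-2H-pyran ring ⇐ prenal condensation and oxa-6π electrocyclization on a 2-bromoresorcinol whose bromine later becomes the prenyl group.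
3. C2–OH ⇐ ozonolysis of the propenyl group left by the key aromatic Claisen [3,3] rearrangement, which makes the C3–aryl bond with 1,3-chirality transfer.
4. The (R,E)-aryl allyl ether ⇐ Mitsunobu inversion of an (S,E)-allylic alcohol ⇐ (S)-but-3-yn-2-ol plus a benzylic bromide.
5. Ring order: both benzene rings are bought; the 2H-pyran forms in step 8 and the dihydropyran (ring C) in step 10.

## Route

Step 1
Reactants: 1 3-bromo-4-methylphenol
Product: 2 2-bromo-4-(methoxymethoxy)-1-methylbenzene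
Conditions: NaH, THF/DMF, 0 °C; MOMCl, 0 °C → rt
Reagents that add atoms: chloromethyl methyl ether (MOMCl), COCCl
Why: Williamson-type O-alkylation of the phenoxide gives a MOM acetal that survives the later basic, organometallic and thermal steps.

Step 2
Reactants: 2 2-bromo-4-(methoxymethoxy)-1-methylbenzene
Product: 3 2-bromo-1-(bromomethyl)-4-(methoxymethoxy)benzene
Conditions: NBS (1.05 equiv), AIBN (cat.), PhCF3, 80 °C
Reagents that add atoms: N-bromosuccinimide, O=C1CCC(=O)N1Br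
Why: Wohl–Ziegler radical bromination at the only benzylic C–H position.

Step 3
Reactants: 3 2-bromo-1-(bromomethyl)-4-(methoxymethoxy)benzene, 4 (S)-but-3-yn-2-ol
Product: 6 (2S)-5-[2-bromo-4-(methoxymethoxy)phenyl]pent-3-yn-2-ol, via bromomagnesium alkynide alkoxide 5 (not isolated)
Conditions: 4 (1.5 equiv), EtMgBr (3 equiv), THF, 0 → 45 °C; CuBr·SMe2 (10 mol%), then 3, 50 °C; aq. NH4Cl
Reagents that add atoms: none
Why: Copper-catalysed sp–sp3 coupling of the alkynyl Grignard with the benzylic bromide; the carbinol stereocentre is not touched and the aryl bromide is inert.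

Step 4
Reactants: 6 (2S)-5-[2-bromo-4-(methoxymethoxy)phenyl]pent-3-yn-2-ol
Product: 7 (2S,3E)-5-[2-bromo-4-(methoxymethoxy)phenyl]pent-3-en-2-ol
Conditions: Red-Al (3 equiv), THF, 0 °C → rt; aq. Rochelle salt
Reagents that add atoms: none
Why: Alkoxide-directed trans-hydroalumination of the propargylic alcohol gives only the E-alkene and leaves the stereocentre alone.

Step 5
Reactants: 7 (2S,3E)-5-[2-bromo-4-(methoxymethoxy)phenyl]pent-3-en-2-ol, 8 2-bromobenzene-1,3-diol
Product: 9 2-bromo-3-{[(2R,3E)-5-[2-bromo-4-(methoxymethoxy)phenyl]pent-3-en-2-yl]oxy}phenol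
Conditions: 8 (3 equiv), PPh3, DIAD, THF, 0 °C → rt
Reagents that add atoms: none
Why: Mitsunobu etherification proceeds by SN2 inversion (S → R) at the carbinol carbon; excess diol limits bis-etherification.

Step 6
Reactants: 9 2-bromo-3-{[(2R,3E)-5-[2-bromo-4-(methoxymethoxy)phenyl]pent-3-en-2-yl]oxy}phenol
Product: 11 2-bromo-4-[(2S,3E)-1-[2-bromo-4-(methoxymethoxy)phenyl]pent-3-en-2-yl]benzene-1,3-diol, via ortho-dienone 10 (not isolated)
Conditions: PhNEt2 (degassed), 185 °C, 3 h
Reagents that add atoms: none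
Why: Aromatic Claisen [3,3] rearrangement through a chair transition state (methyl equatorial) transfers chirality suprafacially from the C–O carbon to the new benzylic C–C bond (R,E-ether → S centre, the future C3); bromine blocks the other ortho position.

Step 7
Reactants: 11 2-bromo-4-[(2S,3E)-1-[2-bromo-4-(methoxymethoxy)phenyl]pent-3-en-2-yl]benzene-1,3-diol
Product: 13 2-bromo-4-[(2R)-1-[2-bromo-4-(methoxymethoxy)phenyl]-3-hydroxypropan-2-yl]benzene-1,3-diol, via alpha-aryl aldehyde 12 (not isolated)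
Conditions: O3, CH2Cl2/MeOH 4:1, −78 °C (Sudan III end point); then NaBH4, −78 → 0 °C
Reagents that add atoms: ozone, [O-][O+]=O
Why: Ozonolysis with reductive work-up excises the propenyl terminus to leave the primary alcohol; the stereocentre keeps its geometry (S → R is only a CIP priority change).

Step 8
Reactants: 13 2-bromo-4-[(2R)-1-[2-bromo-4-(methoxymethoxy)phenyl]-3-hydroxypropan-2-yl]benzene-1,3-diol, 14 3-methylbut-2-enal
Product: 16 8-bromo-6-[(2R)-1-[2-bromo-4-(methoxymethoxy)phenyl]-3-hydroxypropan-2-yl]-2,2-dimethyl-2H-chromen-7-ol, via ortho-quinone methide 15 (not isolated)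
Conditions: 14 (2 equiv), ethylenediamine diacetate (20 mol%), toluene, 110 °C
Reagents that add atoms: none
Why: Knoevenagel-type condensation at the only free activated ring carbon, then oxa-6π electrocyclization of the ortho-quinone methide, closes the 2H-pyran on the only OH with a free ortho carbon.

Step 9
Reactants: 16 8-bromo-6-[(2R)-1-[2-bromo-4-(methoxymethoxy)phenyl]-3-hydroxypropan-2-yl]-2,2-dimethyl-2H-chromen-7-ol
Product: 17 (2R)-3-[2-bromo-4-(methoxymethoxy)phenyl]-2-[8-bromo-7-(methoxymethoxy)-2,2-dimethyl-2H-chromen-6-yl]propan-1-ol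
Conditions: MOMCl (1.2 equiv), K2CO3, acetone, 40 °C
Reagents that add atoms: chloromethyl methyl ether (MOMCl), COCCl
Why: Selective O-alkylation of the acidic ortho-bromophenoxide (carbonate does not deprotonate the primary alcohol) masks the phenol, which would otherwise compete in the ring closure.

Step 10
Reactants: 17 (2R)-3-[2-bromo-4-(methoxymethoxy)phenyl]-2-[8-bromo-7-(methoxymethoxy)-2,2-dimethyl-2H-chromen-6-yl]propan-1-ol
Product: 18 (3R)-3-[8-bromo-7-(methoxymethoxy)-2,2-dimethyl-2H-chromen-6-yl]-7-(methoxymethoxy)chromane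
Conditions: CuI (10 mol%), 3,4,7,8-tetramethyl-1,10-phenanthroline (20 mol%), Cs2CO3, toluene, 110 °C
Reagents that add atoms: none
Why: Ullmann-type intramolecular C–O coupling closes the six-membered ring at the unhindered aryl bromide; the di-ortho-oxygenated bromide on the chromene is too hindered to react and the stereocentre is remote.

Step 11
Reactants: 18 (3R)-3-[8-bromo-7-(methoxymethoxy)-2,2-dimethyl-2H-chromen-6-yl]-7-(methoxymethoxy)chromane, 19 1-bromo-3-methylbut-2-ene
Product: 21 (3R)-7-(methoxymethoxy)-3-[7-(methoxymethoxy)-2,2-dimethyl-8-(3-methylbut-2-en-1-yl)-2H-chromen-6-yl]chromane, via aryllithium 20 (not isolated)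
Conditions: n-BuLi (1.1 equiv), THF, −78 °C; CuI (10 mol%), then 19, −78 → 0 °C
Reagents that add atoms: none
Why: Bromine–lithium exchange at the only remaining bromide, then copper-catalysed SN2 allylation, installs the prenyl group between the two oxygens.

Step 12
Reactants: 21 (3R)-7-(methoxymethoxy)-3-[7-(methoxymethoxy)-2,2-dimethyl-8-(3-methylbut-2-en-1-yl)-2H-chromen-6-yl]chromane
Product: 22 (3R)-3-[7-hydroxy-2,2-dimethyl-8-(3-methylbut-2-en-1-yl)-2H-chromen-6-yl]chroman-7-ol
Conditions: 3 M aq. HCl/MeOH (1:5), 45 °C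
Reagents that add atoms: none
Why: Acid-catalysed acetal methanolysis removes both MOM groups under conditions mild enough for the chromene and the ortho-prenylphenol.

## Compound list

1 | 3-bromo-4-methylphenol | Cc1ccc(O)cc1Br | starting material
2 | 2-bromo-4-(methoxymethoxy)-1-methylbenzene | Cc1ccc(OCOC)cc1Br | intermediate
3 | 2-bromo-1-(bromomethyl)-4-(methoxymethoxy)benzene | BrCc1ccc(OCOC)cc1Br | intermediate
4 | (S)-but-3-yn-2-ol | C[C@H](O)C#C | starting material
5 | bromomagnesium alkynide alkoxide of (S)-but-3-yn-2-ol | C[C@H](O[Mg]Br)C#C[Mg]Br | intermediate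
6 | (2S)-5-[2-bromo-4-(methoxymethoxy)phenyl]pent-3-yn-2-ol | C[C@H](O)C#CCc1ccc(OCOC)cc1Br | intermediate
7 | (2S,3E)-5-[2-bromo-4-(methoxymethoxy)phenyl]pent-3-en-2-ol | C[C@H](O)/C=C/Cc1ccc(OCOC)cc1Br | intermediate
8 | 2-bromobenzene-1,3-diol (2-bromoresorcinol) | Oc1cccc(O)c1Br | starting material
9 | 2-bromo-3-{[(2R,3E)-5-[2-bromo-4-(methoxymethoxy)phenyl]pent-3-en-2-yl]oxy}phenol | C[C@@H](Oc1cccc(O)c1Br)/C=C/Cc1ccc(OCOC)cc1Br | intermediate
10 | 2-bromo-3-hydroxy-6-[(2S,3E)-1-[2-bromo-4-(methoxymethoxy)phenyl]pent-3-en-2-yl]cyclohexa-2,4-dien-1-one (ring C6 configuration undefined) | C/C=C/[C@H](Cc1ccc(OCOC)cc1Br)C1C=CC(O)=C(Br)C1=O | intermediate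
11 | 2-bromo-4-[(2S,3E)-1-[2-bromo-4-(methoxymethoxy)phenyl]pent-3-en-2-yl]benzene-1,3-diol | C/C=C/[C@H](Cc1ccc(OCOC)cc1Br)c1ccc(O)c(Br)c1O | intermediate
12 | (2R)-3-[2-bromo-4-(methoxymethoxy)phenyl]-2-(3-bromo-2,4-dihydroxyphenyl)propanal | O=C[C@H](Cc1ccc(OCOC)cc1Br)c1ccc(O)c(Br)c1O | intermediate
13 | 2-bromo-4-[(2R)-1-[2-bromo-4-(methoxymethoxy)phenyl]-3-hydroxypropan-2-yl]benzene-1,3-diol | OC[C@H](Cc1ccc(OCOC)cc1Br)c1ccc(O)c(Br)c1O | intermediate
14 | 3-methylbut-2-enal (prenal) | CC(C)=CC=O | starting material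
15 | 2-bromo-3-hydroxy-4-[(2R)-1-[2-bromo-4-(methoxymethoxy)phenyl]-3-hydroxypropan-2-yl]-6-(3-methylbut-2-en-1-ylidene)cyclohexa-2,4-dien-1-one | OC[C@H](Cc1ccc(OCOC)cc1Br)C1=CC(=CC=C(C)C)C(=O)C(Br)=C1O | intermediate
16 | 8-bromo-6-[(2R)-1-[2-bromo-4-(methoxymethoxy)phenyl]-3-hydroxypropan-2-yl]-2,2-dimethyl-2H-chromen-7-ol | OC[C@H](Cc1ccc(OCOC)cc1Br)c1cc2C=CC(C)(C)Oc2c(Br)c1O | intermediate
17 | (2R)-3-[2-bromo-4-(methoxymethoxy)phenyl]-2-[8-bromo-7-(methoxymethoxy)-2,2-dimethyl-2H-chromen-6-yl]propan-1-ol | OC[C@H](Cc1ccc(OCOC)cc1Br)c1cc2C=CC(C)(C)Oc2c(Br)c1OCOC | intermediate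
18 | (3R)-3-[8-bromo-7-(methoxymethoxy)-2,2-dimethyl-2H-chromen-6-yl]-7-(methoxymethoxy)chromane | COCOc1c(Br)c2OC(C)(C)C=Cc2cc1[C@@H]1COc2cc(OCOC)ccc2C1 | intermediate
19 | 1-bromo-3-methylbut-2-ene (prenyl bromide) | CC(C)=CCBr | starting material
20 | {6-[(3R)-7-(methoxymethoxy)chroman-3-yl]-7-(methoxymethoxy)-2,2-dimethyl-2H-chromen-8-yl}lithium | COCOc1c([Li])c2OC(C)(C)C=Cc2cc1[C@@H]1COc2cc(OCOC)ccc2C1 | intermediate
21 | (3R)-7-(methoxymethoxy)-3-[7-(methoxymethoxy)-2,2-dimethyl-8-(3-methylbut-2-en-1-yl)-2H-chromen-6-yl]chromane | COCOc1c(CC=C(C)C)c2OC(C)(C)C=Cc2cc1[C@@H]1COc2cc(OCOC)ccc2C1 | intermediate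
22 | (3R)-3-[7-hydroxy-2,2-dimethyl-8-(3-methylbut-2-en-1-yl)-2H-chromen-6-yl]chroman-7-ol | CC(C)=CCc1c(O)c([C@@H]2COc3cc(O)ccc3C2)cc2c1OC(C)(C)C=C2 | target

## Step count and risk

Total step count: 12. Longest linear sequence: 12 (1 → 22).

**Step 7** (ozonolysis of 11 with two free phenols on an electron-rich ring; risk of ring over-oxidation and of epimerising aldehyde 12). The fallback sets out from 11 and comes back at 13. Acetylation of both phenols (Ac2O, pyridine, cat. DMAP) gives 2-bromo-4-[(2S,3E)-1-[2-bromo-4-(methoxymethoxy)phenyl]pent-3-en-2-yl]-1,3-phenylene diacetate F1. Its deactivated ring allows an ozone-free Lemieux–Johnson cleavage (cat. OsO4, NaIO4, 2,6-lutidine, dioxane/water) to 2-bromo-4-[(2R)-1-[2-bromo-4-(methoxymethoxy)phenyl]-3-oxopropan-2-yl]-1,3-phenylene diacetate F2. NaBH4 (MeOH, 0 °C) then gives 2-bromo-4-[(2R)-1-[2-bromo-4-(methoxymethoxy)phenyl]-3-hydroxypropan-2-yl]-1,3-phenylene diacetate F3, and K2CO3/MeOH removes the acetates (including any that migrated to the primary OH) to give 13.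

**Step 8** (chromene annulation on a bromine-deactivated resorcinol carrying a free primary alcohol). The fallback sets out from 13 and comes back at 16. Alkylation of the less hindered phenol with 3-chloro-3-methylbut-1-yne (K2CO3, cat. KI, cat. CuI, acetone, reflux) gives 2-bromo-6-[(2R)-1-[2-bromo-4-(methoxymethoxy)phenyl]-3-hydroxypropan-2-yl]-3-[(2-methylbut-3-yn-2-yl)oxy]phenol F4. Heating it (PhNEt2, 160 °C) triggers propargyl Claisen rearrangement to the only free ortho carbon, 1,5-H shift and oxa-6π electrocyclization to give 16.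

**Step 12** (acidic removal of two MOM groups in the presence of an ortho-prenylphenol and a chromene; risk of prenyl cyclisation or alkene hydration). The fallback sets out from 18 and comes back at 22. The MOM groups are removed before any prenyl group is present (3 M HCl/MeOH, 45 °C) to give (3R)-3-(8-bromo-7-hydroxy-2,2-dimethyl-2H-chromen-6-yl)chroman-7-ol F5. The prenyl group is then installed by Suzuki–Miyaura coupling with prenylboronic acid pinacol ester (Pd(OAc)2, bulky biarylphosphine chosen for linear selectivity, K3PO4, THF/water, 40 °C), which tolerates the free phenols and gives 22 directly.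

## Further compounds

F1 | step 7 | 2-bromo-4-[(2S,3E)-1-[2-bromo-4-(methoxymethoxy)phenyl]pent-3-en-2-yl]-1,3-phenylene diacetate | C/C=C/[C@H](Cc1ccc(OCOC)cc1Br)c1ccc(OC(C)=O)c(Br)c1OC(C)=O
F2 | step 7 | 2-bromo-4-[(2R)-1-[2-bromo-4-(methoxymethoxy)phenyl]-3-oxopropan-2-yl]-1,3-phenylene diacetate | O=C[C@H](Cc1ccc(OCOC)cc1Br)c1ccc(OC(C)=O)c(Br)c1OC(C)=O
F3 | step 7 | 2-bromo-4-[(2R)-1-[2-bromo-4-(methoxymethoxy)phenyl]-3-hydroxypropan-2-yl]-1,3-phenylene diacetate | OC[C@H](Cc1ccc(OCOC)cc1Br)c1ccc(OC(C)=O)c(Br)c1OC(C)=O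
F4 | step 8 | 2-bromo-6-[(2R)-1-[2-bromo-4-(methoxymethoxy)phenyl]-3-hydroxypropan-2-yl]-3-[(2-methylbut-3-yn-2-yl)oxy]phenol | OC[C@H](Cc1ccc(OCOC)cc1Br)c1ccc(OC(C)(C)C#C)c(Br)c1O
F5 | step 12 | (3R)-3-(8-bromo-7-hydroxy-2,2-dimethyl-2H-chromen-6-yl)chroman-7-ol | Oc1c(Br)c2OC(C)(C)C=Cc2cc1[C@@H]1COc2cc(O)ccc2C1
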